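**Plan**

- Atom labels: oxepane O1, C2 (quaternary), C3 (CHOAc), C4, C5, C6 (ylidene), C7; side chain on C2: C1′–C3′ (CH2), C4′ (CHMe), C5′ (CHOH), C6′, C7′=C8′.
- Retrosynthesis: C5′–OH comes from C5′–B. C3′–C4′ and C5′–C6′ are cut in one operation (iodide 15 plus a boron ate complex carrying a (Z)-propenyl and a prenyl group). Then O1–C2 (epoxide opening), C5–C6 (B-alkyl Suzuki) and C3–C4 (alkenylalane plus ethylene oxide).
- Enabling feature: C4′ (Me, H) and C5′ (OH, H) are adjacent sp3 carbons, each flanked by a CH2, with Me/OH syn. This is the pattern left by anti addition of two carbon groups across a (Z)-CH3CH=CH–B unit whose boron becomes the C5′ hydroxyl.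
- Forward: chloroalkyne → (E)-homoallylic iodide → (2E,6E)-dienoate (exocyclic alkene geometry fixed while acyclic) → epoxide → oxepane (the only ring) → iodide 15 → side chain by the three-component coupling → acetylation → C–B oxidation last.
- Stereochemistry: C3 from the Shi epoxidation; C2 by inversion in the epoxide opening; C4′/C5′ relative from the Z alkene plus anti addition, absolute from the chiral nickel ligand; alkene geometries from syn carboalumination and anti hydroiodination followed by retentive coupling.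

Key step: step 10

Assumption: the sense of induction of the nickel catalyst on this new substrate is not known in advance, so the Ph-Pybox antipode (both are commercial) that gives the (4′R,5′R) series is taken from a first screening run.

Step 1
Reactants: 1 5-chloropent-1-yne
Product: 4 (E)-7-chloro-4-methylhept-3-en-1-ol, via alkenylalane 2 (not isolated), via lithium alanate 3 (not isolated)
Conditions: Me3Al, Cp2ZrCl2 (cat.), CH2Cl2, rt; then n-BuLi, hexane/THF, −78 °C; ethylene oxide, −78 → 0 °C; dil. HCl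
Reagents that add atoms: trimethylaluminium C[Al](C)C; ethylene oxide C1CO1
Why: Zr-catalysed methylalumination (Negishi carboalumination) adds Me and Al syn across the alkyne, which sets the E trisubstituted alkene, and the derived alanate opens ethylene oxide with retention of alkene geometry while the alkyl chloride is inert.

Step 2
Reactants: 4 (E)-7-chloro-4-methylhept-3-en-1-ol
Product: 5 (E)-7-chloro-1-iodo-4-methylhept-3-ene
Conditions: I2, PPh3, imidazole, CH2Cl2, 0 °C → rt
Reagents that add atoms: iodine II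
Why: Appel-type iodination of a primary alcohol (SN2 on the alkoxyphosphonium ion) should leave the alkene and the chloride untouched.

Step 3
Reactants: 6 ethyl 4-hydroxybut-2-ynoate
Product: 7 ethyl (Z)-4-hydroxy-3-iodobut-2-enoate
Conditions: NaI, AcOH, MeCN, 80 °C
Reagents that add atoms: sodium iodide [Na+].[I-]
Why: Conjugate hydroiodination of a 2-ynoate (iodide at C3, anti protonation at C2) should give the Z iodoenoate, in which CH2OH is trans to the ester and cannot lactonise.

Step 4
Reactants: 5 (E)-7-chloro-1-iodo-4-methylhept-3-ene; 7 ethyl (Z)-4-hydroxy-3-iodobut-2-enoate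
Product: 10 ethyl (2E,6E)-10-chloro-3-(hydroxymethyl)-7-methyldeca-2,6-dienoate, via alkyllithium 8 (not isolated), via borinate complex 9 (not isolated)
Conditions: 5, t-BuLi (2 equiv), Et2O, −78 °C; B-MeO-9-BBN, THF, → rt; then 7, Pd(dppf)Cl2 (cat.), K3PO4 (aq), DMF, rt
Reagents that add atoms: none
Why: B-alkyl Suzuki–Miyaura coupling proceeds with retention at the vinyl iodide, so the new chain ends up cis to the ester, which is the E geometry of the target's exocyclic alkene; the free hydroxyl, ester and alkyl chloride are tolerated.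

Step 5
Reactants: 10 ethyl (2E,6E)-10-chloro-3-(hydroxymethyl)-7-methyldeca-2,6-dienoate
Product: 11 ethyl (2E)-5-[(2R,3R)-3-(3-chloropropyl)-3-methyloxiran-2-yl]-3-(hydroxymethyl)pent-2-enoate
Conditions: D-fructose-derived Shi ketone (cat.), Oxone, K2CO3, Bu4NHSO4, MeCN/DMM/aq. buffer (pH ca. 10.5), 0 °C
Reagents that add atoms: Oxone (potassium peroxymonosulfate) [K+].[O-]S(=O)(=O)OO
Why: In the Shi epoxidation the chiral dioxirane attacks only the electron-rich trisubstituted alkene (the enoate is inert) and, through the spiro transition state, should give the (R,R)-epoxide of an E trisubstituted alkene, which fixes the future C3 and, after inversion, C2.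

Step 6
Reactants: 11 ethyl (2E)-5-[(2R,3R)-3-(3-chloropropyl)-3-methyloxiran-2-yl]-3-(hydroxymethyl)pent-2-enoate
Product: 12 ethyl (2E)-2-[(2S,3R)-2-(3-chloropropyl)-3-hydroxy-2-methyloxepan-6-ylidene]acetate
Conditions: CSA (cat.), CH2Cl2, −20 → 0 °C
Reagents that add atoms: none
Why: In this acid-catalysed hydroxy-epoxide cyclisation the C7 hydroxyl should open the protonated epoxide at its tertiary carbon (Markovnikov, 7-endo-tet) with inversion, giving C2 (S), while C3 keeps the epoxide oxygen (R).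

Step 7
Reactants: 12 ethyl (2E)-2-[(2S,3R)-2-(3-chloropropyl)-3-hydroxy-2-methyloxepan-6-ylidene]acetate
Product: 13 (2S,3R,6E)-2-(3-chloropropyl)-6-(2-hydroxyethylidene)-2-methyloxepan-3-ol
Conditions: DIBAL-H, CH2Cl2, −78 → −20 °C; Rochelle salt
Reagents that add atoms: none
Why: DIBAL reduces the enoate 1,2 to the allylic alcohol without touching the alkene geometry or the alkyl chloride.

Step 8
Reactants: 13 (2S,3R,6E)-2-(3-chloropropyl)-6-(2-hydroxyethylidene)-2-methyloxepan-3-ol
Product: 14 (2S,3R,6E)-2-(3-chloropropyl)-2-methyl-3-(triethylsilyloxy)-6-[2-(triethylsilyloxy)ethylidene]oxepane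
Conditions: TESOTf, 2,6-lutidine, CH2Cl2, −78 → 0 °C
Reagents that add atoms: triethylsilyl triflate CC[Si](CC)(CC)OS(=O)(=O)C(F)(F)F
Why: Silyl triflate silylation protects both the primary allylic and the hindered secondary hydroxyl for the organometallic key step.

Step 9
Reactants: 14 (2S,3R,6E)-2-(3-chloropropyl)-2-methyl-3-(triethylsilyloxy)-6-[2-(triethylsilyloxy)ethylidene]oxepane
Product: 15 (2S,3R,6E)-2-(3-iodopropyl)-2-methyl-3-(triethylsilyloxy)-6-[2-(triethylsilyloxy)ethylidene]oxepane
Conditions: NaI, NaHCO3, butan-2-one, 80 °C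
Reagents that add atoms: sodium iodide [Na+].[I-]
Why: Finkelstein exchange on an unhindered primary chloride is driven by precipitation of NaCl, and the buffered neutral medium spares the silyl ethers.

Step 10
Reactants: 15 (2S,3R,6E)-2-(3-iodopropyl)-2-methyl-3-(triethylsilyloxy)-6-[2-(triethylsilyloxy)ethylidene]oxepane; 16 4,4,5,5-tetramethyl-2-(3-methylbut-2-en-1-yl)-1,3,2-dioxaborolane; 17 (Z)-1-bromoprop-1-ene
Product: 20 (2S,3R,6E)-2-[(4R,5R)-4,8-dimethyl-5-(4,4,5,5-tetramethyl-1,3,2-dioxaborolan-2-yl)non-7-en-1-yl]-2-methyl-3-(triethylsilyloxy)-6-[2-(triethylsilyloxy)ethylidene]oxepane, via propenyllithium 18 (not isolated), via borate complex 19 (not isolated)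
Conditions: 17, t-BuLi (2 equiv), Et2O/THF, −78 °C; 16, −78 °C → rt; then 15 (limiting), NiBr2·glyme (cat.), Ph-Pybox (cat.), THF/DMSO, rt
Reagents that add atoms: none
Why: Proposed new method: the nickel–Pybox catalyst converts iodide 15 into an electrophilic alkylnickel species that binds the propenyl C=C of borate 19, the prenyl group migrates from boron to the boron-bearing carbon C5′ on the face opposite nickel (metal-induced 1,2-metallate rearrangement), and C(sp3)–C(sp3) reductive elimination at C4′ forms the C3′–C4′ bond with retention, so that 15 and the nine-carbon borate are joined and the C5′–C6′ bond is made in the same event. The closest known reaction types are the nickel-catalysed enantioselective conjunctive coupling of vinylboron ate complexes with unactivated primary alkyl iodides and the palladium-catalysed diastereoselective conjunctive coupling of β-substituted alkenylboron ate complexes; the extension lies in combining a β-methyl alkenyl group and an allylic migrating group in the nickel/alkyl iodide manifold. No ring is closed. C4′ and C5′ are created together: their relative configuration (methyl and boron syn in the extended chain) follows from net anti addition of C6′ and C3′ across the Z double bond, and their absolute configuration from the alkene face selected by the chiral ligand, the oxepane stereocentres being too remote to interfere. The step needs reaction at the propenyl and not the prenyl π-bond, and metallate shift in preference to direct boron-to-nickel transfer; the propenyl carbon is bonded directly to the electron-rich tetracoordinate boron and is less hindered than the trisubstituted prenyl terminus, and the four-coordinate pinacol boronate is slow to transmetalate. Boron ends on C5′ and serves as the protected hydroxyl until step 13.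

Step 11
Reactants: 20 (2S,3R,6E)-2-[(4R,5R)-4,8-dimethyl-5-(4,4,5,5-tetramethyl-1,3,2-dioxaborolan-2-yl)non-7-en-1-yl]-2-methyl-3-(triethylsilyloxy)-6-[2-(triethylsilyloxy)ethylidene]oxepane
Product: 21 (2S,3R,6E)-2-[(4R,5R)-4,8-dimethyl-5-(4,4,5,5-tetramethyl-1,3,2-dioxaborolan-2-yl)non-7-en-1-yl]-6-(2-hydroxyethylidene)-2-methyloxepan-3-ol
Conditions: PPTS (cat.), MeOH/CH2Cl2, 0 °C → rt
Reagents that add atoms: none
Why: Mild acid-catalysed methanolysis removes both triethylsilyl ethers, and the secondary alkyl pinacol boronate and the alkenes should be stable to it.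

Step 12
Reactants: 21 (2S,3R,6E)-2-[(4R,5R)-4,8-dimethyl-5-(4,4,5,5-tetramethyl-1,3,2-dioxaborolan-2-yl)non-7-en-1-yl]-6-(2-hydroxyethylidene)-2-methyloxepan-3-ol
Product: 22 (2E)-2-[(2S,3R)-3-acetoxy-2-[(4R,5R)-4,8-dimethyl-5-(4,4,5,5-tetramethyl-1,3,2-dioxaborolan-2-yl)non-7-en-1-yl]-2-methyloxepan-6-ylidene]ethyl acetate
Conditions: Ac2O, pyridine, DMAP (cat.), CH2Cl2, rt
Reagents that add atoms: acetic anhydride CC(=O)OC(C)=O
Why: DMAP-catalysed acetylation esterifies the two hydroxyls, while the C5′ oxygen is still masked as the C–B bond and so cannot be acetylated.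

Step 13
Reactants: 22 (2E)-2-[(2S,3R)-3-acetoxy-2-[(4R,5R)-4,8-dimethyl-5-(4,4,5,5-tetramethyl-1,3,2-dioxaborolan-2-yl)non-7-en-1-yl]-2-methyloxepan-6-ylidene]ethyl acetate
Product: 23 (2E)-2-[(2S,3R)-3-acetoxy-2-[(4R,5R)-5-hydroxy-4,8-dimethylnon-7-en-1-yl]-2-methyloxepan-6-ylidene]ethyl acetate (target)
Conditions: NaBO3·4H2O, THF/H2O, 0 °C → rt
Reagents that add atoms: sodium perborate [Na+].[O-]OB=O
Why: Perborate oxidation of the C–B bond (1,2-shift of carbon from boron to oxygen with retention) should unveil the C5′ hydroxyl as R under weakly basic conditions that spare the two acetates.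

**Compound list**

1 | 5-chloropent-1-yne | C#CCCCCl | starting material
2 | (E)-(5-chloro-2-methylpent-1-en-1-yl)dimethylalane | C[Al](C)/C=C(\C)CCCCl | intermediate
3 | lithium (E)-butyl(5-chloro-2-methylpent-1-en-1-yl)dimethylalanate | [Li+].CCCC[Al-](C)(C)/C=C(\C)CCCCl | intermediate
4 | (E)-7-chloro-4-methylhept-3-en-1-ol | OCC/C=C(\C)CCCCl | intermediate
5 | (E)-7-chloro-1-iodo-4-methylhept-3-ene | ICC/C=C(\C)CCCCl | intermediate
6 | ethyl 4-hydroxybut-2-ynoate | CCOC(=O)C#CCO | starting material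
7 | ethyl (Z)-4-hydroxy-3-iodobut-2-enoate | CCOC(=O)/C=C(\I)CO | intermediate
8 | (E)-(7-chloro-4-methylhept-3-en-1-yl)lithium | [Li]CC/C=C(\C)CCCCl | intermediate
9 | lithium B-[(E)-7-chloro-4-methylhept-3-en-1-yl]-B-methoxy-9-borabicyclo[3.3.1]nonane ate complex | [Li+].CO[B-]1(CC/C=C(\C)CCCCl)C2CCCC1CCC2 | intermediate
10 | ethyl (2E,6E)-10-chloro-3-(hydroxymethyl)-7-methyldeca-2,6-dienoate | CCOC(=O)/C=C(\CC/C=C(\C)CCCCl)CO | intermediate
11 | ethyl (2E)-5-[(2R,3R)-3-(3-chloropropyl)-3-methyloxiran-2-yl]-3-(hydroxymethyl)pent-2-enoate | CCOC(=O)/C=C(\CC[C@H]1O[C@]1(C)CCCCl)CO | intermediate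
12 | ethyl (2E)-2-[(2S,3R)-2-(3-chloropropyl)-3-hydroxy-2-methyloxepan-6-ylidene]acetate | CCOC(=O)/C=C1\CC[C@@H](O)[C@](C)(CCCCl)OC1 | intermediate
13 | (2S,3R,6E)-2-(3-chloropropyl)-6-(2-hydroxyethylidene)-2-methyloxepan-3-ol | OC/C=C1\CC[C@@H](O)[C@](C)(CCCCl)OC1 | intermediate
14 | (2S,3R,6E)-2-(3-chloropropyl)-2-methyl-3-(triethylsilyloxy)-6-[2-(triethylsilyloxy)ethylidene]oxepane | CC[Si](CC)(CC)OC/C=C1\CC[C@@H](O[Si](CC)(CC)CC)[C@](C)(CCCCl)OC1 | intermediate
15 | (2S,3R,6E)-2-(3-iodopropyl)-2-methyl-3-(triethylsilyloxy)-6-[2-(triethylsilyloxy)ethylidene]oxepane | CC[Si](CC)(CC)OC/C=C1\CC[C@@H](O[Si](CC)(CC)CC)[C@](C)(CCCI)OC1 | intermediate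
16 | 4,4,5,5-tetramethyl-2-(3-methylbut-2-en-1-yl)-1,3,2-dioxaborolane (prenylboronic acid pinacol ester) | CC(C)=CCB1OC(C)(C)C(C)(C)O1 | starting material
17 | (Z)-1-bromoprop-1-ene | C/C=C\Br | starting material
18 | (Z)-prop-1-en-1-yllithium | C/C=C\[Li] | intermediate
19 | lithium 4,4,5,5-tetramethyl-2-(3-methylbut-2-en-1-yl)-2-[(Z)-prop-1-en-1-yl]-1,3,2-dioxaborolan-2-uide | [Li+].C/C=C\[B-]1(CC=C(C)C)OC(C)(C)C(C)(C)O1 | intermediate
20 | (2S,3R,6E)-2-[(4R,5R)-4,8-dimethyl-5-(4,4,5,5-tetramethyl-1,3,2-dioxaborolan-2-yl)non-7-en-1-yl]-2-methyl-3-(triethylsilyloxy)-6-[2-(triethylsilyloxy)ethylidene]oxepane | CC[Si](CC)(CC)OC/C=C1\CC[C@@H](O[Si](CC)(CC)CC)[C@](C)(CCC[C@@H](C)[C@H](B2OC(C)(C)C(C)(C)O2)CC=C(C)C)OC1 | intermediate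
21 | (2S,3R,6E)-2-[(4R,5R)-4,8-dimethyl-5-(4,4,5,5-tetramethyl-1,3,2-dioxaborolan-2-yl)non-7-en-1-yl]-6-(2-hydroxyethylidene)-2-methyloxepan-3-ol | OC/C=C1\CC[C@@H](O)[C@](C)(CCC[C@@H](C)[C@H](B2OC(C)(C)C(C)(C)O2)CC=C(C)C)OC1 | intermediate
22 | (2E)-2-[(2S,3R)-3-acetoxy-2-[(4R,5R)-4,8-dimethyl-5-(4,4,5,5-tetramethyl-1,3,2-dioxaborolan-2-yl)non-7-en-1-yl]-2-methyloxepan-6-ylidene]ethyl acetate | CC(=O)OC/C=C1\CC[C@@H](OC(C)=O)[C@](C)(CCC[C@@H](C)[C@H](B2OC(C)(C)C(C)(C)O2)CC=C(C)C)OC1 | intermediate
23 | (2E)-2-[(2S,3R)-3-acetoxy-2-[(4R,5R)-5-hydroxy-4,8-dimethylnon-7-en-1-yl]-2-methyloxepan-6-ylidene]ethyl acetate | CC(=O)OC/C=C1\CC[C@@H](OC(C)=O)[C@](C)(CCC[C@@H](C)[C@H](O)CC=C(C)C)OC1 | target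

Total step count: 13. Longest linear sequence: 12 steps (1, 2, 4–13); step 3 is a one-step branch.

**Steps most likely to fail**

1. Step 10 (Proposed new method). What may go wrong: direct transfer of the prenyl or propenyl group from boron to nickel (Suzuki-type coupling) in place of the metallate shift; β-hydride elimination from the secondary alkylnickel intermediate; a free-radical pathway that erodes the C4′ configuration; poor facial control by the ligand. Fallback (known chemistry: two lithiation–borylation homologations), setting out from 15 and returning at 20. Copper-catalysed borylation of 15 (B2pin2, CuI, PPh3, LiOMe, DMF, rt) should give the primary pinacol boronate F1. Ethyl 2,4,6-triisopropylbenzoate is deprotonated with s-BuLi/(−)-sparteine (Et2O, −78 °C) to the (S)-1-lithioethyl benzoate F2. This adds to F1 with retention, and on warming the 1,2-metallate rearrangement (inversion at the carbenoid carbon) forms the C3′–C4′ bond and should give the secondary boronate F3 with 4′R. 4-Methylpent-3-en-1-yl 2,4,6-triisopropylbenzoate F4 (from 4-methylpent-3-en-1-ol, NaH and 2,4,6-triisopropylbenzoyl chloride) is lithiated in the same way to the (S)-lithiated benzoate F5. Its reaction with F3 (C4′ migrates with retention, inversion at the new carbinol carbon) should give 20.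

2. Step 6. What may go wrong: attack of the hydroxyl at the secondary epoxide carbon through the six-membered transition state (6-exo, tetrahydropyran formation), or rearrangement of the tertiary cation (hydride shift to a ketone), so that little oxepane forms. Fallback, setting out from 10 and returning at 14: the oxygen is first fixed on C2 by an intermolecular hydration that has no ring-size bias, and the ring is then closed at O1–C7. 10 is converted into the allylic chloride F6 (MsCl, LiCl, 2,4,6-collidine, DMF, 0 °C). Shi epoxidation as in step 5 should give the epoxide F7. Acid-catalysed hydration (HClO4 cat., THF/H2O, 0 °C; water attacks the tertiary carbon with inversion) should give the diol F8. DIBAL-H (CH2Cl2, −78 °C) gives the allylic alcohol F9. TESOTf/2,6-lutidine (−78 °C) silylates the primary and the secondary hydroxyl to give the tertiary alcohol F10. NaH with Bu4NI in THF/DMF then closes the oxepane by 7-exo-tet displacement of the allylic chloride by the tertiary alkoxide, giving 14.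

3. Step 13. What may go wrong: hydrolysis or migration of the acetates, the allylic one first, under the basic peroxide before the hindered secondary C–B bond is oxidised. Fallback, setting out from 20 and returning at 23: the C5′ oxygen is unveiled before acetylation and carried as a silyl ether. 20 is oxidised (NaOH, H2O2, THF, 0 °C) to the alcohol F11. This is silylated (TBSOTf, 2,6-lutidine) to the TBS ether F12. PPTS/MeOH removes only the two triethylsilyl groups to give the diol F13. Ac2O/pyridine/DMAP gives the diacetate F14, and HF·pyridine in THF/pyridine then gives 23.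

**Further compounds**

F1 | step 10 | (2S,3R,6E)-2-methyl-2-[3-(4,4,5,5-tetramethyl-1,3,2-dioxaborolan-2-yl)propyl]-3-(triethylsilyloxy)-6-[2-(triethylsilyloxy)ethylidene]oxepane | CC[Si](CC)(CC)OC/C=C1\CC[C@@H](O[Si](CC)(CC)CC)[C@](C)(CCCB2OC(C)(C)C(C)(C)O2)OC1
F2 | step 10 | (S)-1-lithioethyl 2,4,6-triisopropylbenzoate | C[C@H]([Li])OC(=O)c1c(C(C)C)cc(C(C)C)cc1C(C)C
F3 | step 10 | (2S,3R,6E)-2-methyl-2-[(4R)-4-(4,4,5,5-tetramethyl-1,3,2-dioxaborolan-2-yl)pentyl]-3-(triethylsilyloxy)-6-[2-(triethylsilyloxy)ethylidene]oxepane | CC[Si](CC)(CC)OC/C=C1\CC[C@@H](O[Si](CC)(CC)CC)[C@](C)(CCC[C@@H](C)B2OC(C)(C)C(C)(C)O2)OC1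
F4 | step 10 | 4-methylpent-3-en-1-yl 2,4,6-triisopropylbenzoate | CC(C)=CCCOC(=O)c1c(C(C)C)cc(C(C)C)cc1C(C)C
F5 | step 10 | (S)-1-lithio-4-methylpent-3-en-1-yl 2,4,6-triisopropylbenzoate | CC(C)=CC[C@H]([Li])OC(=O)c1c(C(C)C)cc(C(C)C)cc1C(C)C
F6 | step 6 | ethyl (2E,6E)-10-chloro-3-(chloromethyl)-7-methyldeca-2,6-dienoate | CCOC(=O)/C=C(\CC/C=C(\C)CCCCl)CCl
F7 | step 6 | ethyl (2E)-3-(chloromethyl)-5-[(2R,3R)-3-(3-chloropropyl)-3-methyloxiran-2-yl]pent-2-enoate | CCOC(=O)/C=C(\CC[C@H]1O[C@]1(C)CCCCl)CCl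
F8 | step 6 | ethyl (2E,6R,7S)-10-chloro-3-(chloromethyl)-6,7-dihydroxy-7-methyldec-2-enoate | CCOC(=O)/C=C(\CC[C@@H](O)[C@](C)(CCCCl)O)CCl
F9 | step 6 | (2E,6R,7S)-10-chloro-3-(chloromethyl)-7-methyldec-2-ene-1,6,7-triol | OC/C=C(\CC[C@@H](O)[C@](C)(CCCCl)O)CCl
F10 | step 6 | (2E,6R,7S)-10-chloro-3-(chloromethyl)-7-methyl-1,6-bis(triethylsilyloxy)dec-2-en-7-ol | CC[Si](CC)(CC)OC/C=C(\CC[C@@H](O[Si](CC)(CC)CC)[C@](C)(CCCCl)O)CCl
F11 | step 13 | (2S,3R,6E)-2-[(4R,5R)-5-hydroxy-4,8-dimethylnon-7-en-1-yl]-2-methyl-3-(triethylsilyloxy)-6-[2-(triethylsilyloxy)ethylidene]oxepane | CC[Si](CC)(CC)OC/C=C1\CC[C@@H](O[Si](CC)(CC)CC)[C@](C)(CCC[C@@H](C)[C@H](O)CC=C(C)C)OC1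
F12 | step 13 | (2S,3R,6E)-2-[(4R,5R)-5-(tert-butyldimethylsilyloxy)-4,8-dimethylnon-7-en-1-yl]-2-methyl-3-(triethylsilyloxy)-6-[2-(triethylsilyloxy)ethylidene]oxepane | CC[Si](CC)(CC)OC/C=C1\CC[C@@H](O[Si](CC)(CC)CC)[C@](C)(CCC[C@@H](C)[C@H](O[Si](C)(C)C(C)(C)C)CC=C(C)C)OC1
F13 | step 13 | (2S,3R,6E)-2-[(4R,5R)-5-(tert-butyldimethylsilyloxy)-4,8-dimethylnon-7-en-1-yl]-6-(2-hydroxyethylidene)-2-methyloxepan-3-ol | OC/C=C1\CC[C@@H](O)[C@](C)(CCC[C@@H](C)[C@H](O[Si](C)(C)C(C)(C)C)CC=C(C)C)OC1
F14 | step 13 | (2E)-2-[(2S,3R)-3-acetoxy-2-[(4R,5R)-5-(tert-butyldimethylsilyloxy)-4,8-dimethylnon-7-en-1-yl]-2-methyloxepan-6-ylidene]ethyl acetate | CC(=O)OC/C=C1\CC[C@@H](OC(C)=O)[C@](C)(CCC[C@@H](C)[C@H](O[Si](C)(C)C(C)(C)C)CC=C(C)C)OC1
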